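Ring A is disconnected at C1–C2 and C5–C10 (labdane numbering), which unravels the whole decalin to an acyclic deca-1,7,9-trien-3-one. The key step, an intramolecular Diels–Alder reaction of a 2-silyloxy diene (C2=C3–C4=C5) with an α-methyl enone (C1=C10–C9=O), closes rings A and B at once and sets the trans C5/C10 fusion under control of the C7 silyloxy stereocentre in the chair tether. It exploits the C3 oxygen next to quaternary C4 in ring A (silyl enol ether retron) and sp2 C9 next to quaternary C10 in ring B (activating ketone, later the enol triflate for side-chain coupling). The precursor is a linear dienone made by aldol and Wittig reactions.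

Key step: step 8

Remark on numbering: ring A is C1–C5 with C10 (C3 carries OMe, C4 the two methyls); ring B is C5–C10 (C7 carries OAc, C8=C9 is the ring alkene); the side chain C11–C15 sits on C9 and C13 is its stereocentre.

Assumption: the Z-enol borinate made with (+)-Ipc2BOTf (from (−)-α-pinene) is taken to attack the Re face of aldehyde 7, as the corresponding allylboranes do; if the sense proves opposite, the antipodal reagent is used and nothing else changes.

Step 1
Reactants: 1 (S)-citronellol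
Product: 2 tert-butyl{[(3S)-3,7-dimethyloct-6-en-1-yl]oxy}dimethylsilane
Conditions: TBSCl, imidazole, DMF, 23 °C
Reagents that add atoms: tert-butyldimethylsilyl chloride, CC(C)(C)[Si](C)(C)Cl
Why: Standard imidazole-mediated silylation of the primary alcohol, which leaves the stereocentre (the future C13) untouched.

Step 2
Reactants: 2 tert-butyl{[(3S)-3,7-dimethyloct-6-en-1-yl]oxy}dimethylsilane
Product: 4 (4S)-6-[(tert-butyldimethylsilyl)oxy]-4-methylhexanoic acid, via aldehyde 3 (not isolated)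
Conditions: O3, CH2Cl2, −78 °C; PPh3, −78 → 23 °C; then NaClO2, NaH2PO4, 2-methylbut-2-ene, t-BuOH–H2O, 0 → 23 °C
Reagents that add atoms: ozone, [O-][O+]=O; sodium chlorite, [Na+].[O-]Cl=O
Why: Ozonolysis of the trisubstituted alkene with reductive work-up gives the aldehyde (acetone is lost), and Pinnick oxidation should take it to the acid without touching the silyl ether.

Step 3
Reactants: 4 (4S)-6-[(tert-butyldimethylsilyl)oxy]-4-methylhexanoic acid
Product: 5 tert-butyldimethyl{[(3R)-3-methylpent-4-en-1-yl]oxy}silane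
Conditions: Pb(OAc)4, Cu(OAc)2 (0.1 equiv), pyridine, PhH, 80 °C
Reagents that add atoms: none
Why: Kochi oxidative decarboxylation: the primary radical formed on loss of CO2 is oxidised by the copper salt to the terminal alkene faster than it can abstract hydrogen, which shortens the chain by one carbon and leaves the allylic stereocentre untouched (the descriptor changes to R only by priority).

Step 4
Reactants: 6 2-methylpent-1-en-3-one; 7 3-[(tert-butyldimethylsilyl)oxy]propanal
Product: 9 (4R,5S)-7-[(tert-butyldimethylsilyl)oxy]-5-hydroxy-2,4-dimethylhept-1-en-3-one, via enol borinate 8 (not isolated)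
Conditions: (+)-Ipc2BOTf (from (−)-α-pinene), i-Pr2NEt, CH2Cl2, −78 °C; then 7, −78 → −20 °C; pH 7 buffer, MeOH, 30% H2O2, 0 °C
Reagents that add atoms: none
Why: Paterson aldol: the Z-enol diisopinocampheylborinate reacts through a chair Zimmerman–Traxler transition state to give the syn adduct, and the Ipc ligands select the aldehyde face so that the carbinol (the future C7) is S, the stereocentre that later controls C5 and C10.

Step 5
Reactants: 9 (4R,5S)-7-[(tert-butyldimethylsilyl)oxy]-5-hydroxy-2,4-dimethylhept-1-en-3-one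
Product: 10 (4R,5S)-5,7-bis[(tert-butyldimethylsilyl)oxy]-2,4-dimethylhept-1-en-3-one
Conditions: TBSOTf, 2,6-lutidine, CH2Cl2, −78 °C
Reagents that add atoms: tert-butyldimethylsilyl triflate, CC(C)(C)[Si](C)(C)OS(=O)(=O)C(F)(F)F
Why: Low-temperature silylation of the β-hydroxy ketone blocks retro-aldol and elimination pathways before the chain is extended.

Step 6
Reactants: 10 (4R,5S)-5,7-bis[(tert-butyldimethylsilyl)oxy]-2,4-dimethylhept-1-en-3-one
Product: 11 (4R,5S)-5-[(tert-butyldimethylsilyl)oxy]-7-hydroxy-2,4-dimethylhept-1-en-3-one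
Conditions: HF·pyridine, pyridine, THF, 0 → 23 °C
Reagents that add atoms: none
Why: Buffered HF·pyridine should cleave the unhindered primary silyl ether much faster than the secondary one flanked by the C8 methine.

Step 7
Reactants: 11 (4R,5S)-5-[(tert-butyldimethylsilyl)oxy]-7-hydroxy-2,4-dimethylhept-1-en-3-one; 12 3-(triphenyl-λ5-phosphanylidene)butan-2-one
Product: 14 (3E,6S,7R)-6-[(tert-butyldimethylsilyl)oxy]-3,7,9-trimethyldeca-3,9-diene-2,8-dione, via aldehyde 13 (not isolated)
Conditions: Dess–Martin periodinane, NaHCO3, CH2Cl2, 0 → 23 °C; filter; then 12, PhMe, 70 °C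
Reagents that add atoms: none
Why: Dess–Martin oxidation followed by Wittig olefination with a ketone-stabilised ylide, which reacts only with the aldehyde and gives the E trisubstituted enone (C4=C5 with C6 trans to the carbonyl) needed for the diene.

Step 8
Reactants: 14 (3E,6S,7R)-6-[(tert-butyldimethylsilyl)oxy]-3,7,9-trimethyldeca-3,9-diene-2,8-dione
Product: 16 (2R,3S,4aS,8aS)-3-[(tert-butyldimethylsilyl)oxy]-2,5,8a-trimethyl-6-[(triethylsilyl)oxy]-3,4,4a,7,8,8a-hexahydronaphthalen-1(2H)-one, via silyloxy triene 15 (not isolated)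
Conditions: Et3SiOTf (1.2 equiv), Et3N, CH2Cl2, −78 → 0 °C; then PhMe, BHT (cat.), 23 → 80 °C
Reagents that add atoms: triethylsilyl triflate, CC[Si](CC)(CC)OS(=O)(=O)C(F)(F)F
Why: Triethylsilyl triflate and Et3N enolise the methyl ketone of 14 on its CH3 side (the C9 ketone has only a hindered methine next to the OTBS carbon) to give the 2-silyloxy diene 15, whose diene C2=C3–C4=C5 adds to the α-methyl enone C1=C10 in a type 1 intramolecular Diels–Alder reaction that is asynchronous in the Mukaiyama–Michael sense (C2 to the enone β-carbon C1 first). The closest known reaction types are the thermal cyclisation of deca-1,7,9-trien-3-ones and silyl triflate/amine-mediated intramolecular double Michael reactions. Ring A is closed as the cyclohexene of the [4+2] addition (both new bonds), and ring B is closed by the C5–C10 bond alone, in the fused mode with the four-atom tether C6–C9 in a chair. C10 and C5 are set together: the trans fusion (10-methyl anti to 5-H) comes from the transition state with the C9 carbonyl exo, favoured because the C4 methyl of the diene acts as a steric directing group against the boat-like cis transition state and an α-methyl dienophile has no strong endo bias, while the facial sense is relayed from C7, whose OTBS group (with the C8 methyl of the syn aldol) stays equatorial in the chair tether. Regiochemistry is fixed by the tether and matched electronically, and the E geometry of C4=C5 from step 7 places C6 on the outside of the diene. The step needs chemoselective enolisation and trans over cis fusion, and BHT with dilution should suppress polymerisation of the isopropenyl ketone.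

Step 9
Reactants: 16 (2R,3S,4aS,8aS)-3-[(tert-butyldimethylsilyl)oxy]-2,5,8a-trimethyl-6-[(triethylsilyl)oxy]-3,4,4a,7,8,8a-hexahydronaphthalen-1(2H)-one
Product: 18 (3S,4aS,8aS)-3-[(tert-butyldimethylsilyl)oxy]-2,5,8a-trimethyl-6-[(triethylsilyl)oxy]-3,4,4a,7,8,8a-hexahydronaphthalen-1-yl trifluoromethanesulfonate, via potassium enolate 17 (not isolated)
Conditions: KN(SiMe3)2, THF, −78 °C; PhNTf2, −78 → 0 °C
Reagents that add atoms: N-phenylbis(trifluoromethanesulfonimide), O=S(=O)(N(c1ccccc1)S(=O)(=O)C(F)(F)F)C(F)(F)F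
Why: C10 is quaternary, so the C9 ketone can enolise only towards C8, and O-triflation of that enolate at low temperature (before the β-silyloxy group can eliminate) gives the C8=C9 enol triflate regiospecifically and removes the C8 stereocentre.

Step 10
Reactants: 18 (3S,4aS,8aS)-3-[(tert-butyldimethylsilyl)oxy]-2,5,8a-trimethyl-6-[(triethylsilyl)oxy]-3,4,4a,7,8,8a-hexahydronaphthalen-1-yl trifluoromethanesulfonate; 5 tert-butyldimethyl{[(3R)-3-methylpent-4-en-1-yl]oxy}silane
Product: 20 tert-butyl({(3S)-5-[(3S,4aR,8aS)-3-[(tert-butyldimethylsilyl)oxy]-2,5,8a-trimethyl-6-[(triethylsilyl)oxy]-3,4,4a,7,8,8a-hexahydronaphthalen-1-yl]-3-methylpentyl}oxy)dimethylsilane, via alkylborane 19 (not isolated)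
Conditions: 5, 9-BBN (0.5 M in THF), 0 → 23 °C; then 18, Pd(dppf)Cl2 (5 mol %), AsPh3 (10 mol %), K3PO4 (3 M aq.), DMF, 50 °C
Reagents that add atoms: none
Why: B-alkyl Suzuki–Miyaura coupling: anti-Markovnikov hydroboration of the terminal alkene and cross-coupling with the enol triflate (a 2,6,6-trimethylcyclohexenyl triflate analogue) attaches C11–C15 to C9 and fixes the tetrasubstituted C8=C9 alkene, with C13 taken unchanged from (S)-citronellol.

Step 11
Reactants: 20 tert-butyl({(3S)-5-[(3S,4aR,8aS)-3-[(tert-butyldimethylsilyl)oxy]-2,5,8a-trimethyl-6-[(triethylsilyl)oxy]-3,4,4a,7,8,8a-hexahydronaphthalen-1-yl]-3-methylpentyl}oxy)dimethylsilane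
Product: 22 (4aS,7S,8aR)-7-[(tert-butyldimethylsilyl)oxy]-5-{(3S)-5-[(tert-butyldimethylsilyl)oxy]-3-methylpentyl}-1,1,4a,6-tetramethyl-3,4,4a,7,8,8a-hexahydronaphthalen-2(1H)-one, via lithium enolate 21 (not isolated)
Conditions: MeLi, THF, 0 → 23 °C; then MeI, DMPU, −78 → 0 °C
Reagents that add atoms: iodomethane, CI
Why: Stork–House regiospecific enolate generation from the silyl enol ether and C-methylation at C4 (the same lithium enolate as in the classical reductive methylation of 4-methyl-Δ4-3-ketones) installs the gem-dimethyl group, which creates no new stereocentre.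

Step 12
Reactants: 22 (4aS,7S,8aR)-7-[(tert-butyldimethylsilyl)oxy]-5-{(3S)-5-[(tert-butyldimethylsilyl)oxy]-3-methylpentyl}-1,1,4a,6-tetramethyl-3,4,4a,7,8,8a-hexahydronaphthalen-2(1H)-one
Product: 23 (2S,4aS,7S,8aR)-7-[(tert-butyldimethylsilyl)oxy]-5-{(3S)-5-[(tert-butyldimethylsilyl)oxy]-3-methylpentyl}-1,1,4a,6-tetramethyl-1,2,3,4,4a,7,8,8a-octahydronaphthalen-2-ol
Conditions: NaBH4, MeOH–THF, 0 °C
Reagents that add atoms: none
Why: Hydride reduction of the 4,4-dimethyl-3-ketone should occur by axial attack on the α face (the β face is shielded by the axial 4β and 10β methyls), which gives the equatorial 3β alcohol (C3 S).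

Step 13
Reactants: 23 (2S,4aS,7S,8aR)-7-[(tert-butyldimethylsilyl)oxy]-5-{(3S)-5-[(tert-butyldimethylsilyl)oxy]-3-methylpentyl}-1,1,4a,6-tetramethyl-1,2,3,4,4a,7,8,8a-octahydronaphthalen-2-ol
Product: 24 (13S)-3β-methoxy-7β,15-bis[(tert-butyldimethylsilyl)oxy]labd-8-ene
Conditions: NaH, MeI, THF–DMF, 0 → 23 °C
Reagents that add atoms: iodomethane, CI
Why: Williamson methylation of the only free hydroxyl proceeds with retention at C3 and is compatible with both silyl ethers.

Step 14
Reactants: 24 (13S)-3β-methoxy-7β,15-bis[(tert-butyldimethylsilyl)oxy]labd-8-ene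
Product: 26 (13S)-3β-methoxylabd-8-ene-7β,15-diyl diacetate (the target), via diol 25 (not isolated)
Conditions: Bu4NF, THF, 23 °C; then Ac2O, pyridine, DMAP (cat.), 23 °C
Reagents that add atoms: acetic anhydride, CC(=O)OC(C)=O
Why: Fluoride removes both silyl ethers and DMAP-catalysed acetylation of the C7 and C15 hydroxyls in the same flask proceeds with retention, which completes the target.

Compound list
1 | (S)-citronellol, (3S)-3,7-dimethyloct-6-en-1-ol | C[C@H](CCO)CCC=C(C)C | starting material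
2 | tert-butyl{[(3S)-3,7-dimethyloct-6-en-1-yl]oxy}dimethylsilane | C[C@H](CCO[Si](C)(C)C(C)(C)C)CCC=C(C)C | intermediate
3 | (4S)-6-[(tert-butyldimethylsilyl)oxy]-4-methylhexanal | O=CCC[C@H](C)CCO[Si](C)(C)C(C)(C)C | intermediate (not isolated)
4 | (4S)-6-[(tert-butyldimethylsilyl)oxy]-4-methylhexanoic acid | OC(=O)CC[C@H](C)CCO[Si](C)(C)C(C)(C)C | intermediate
5 | tert-butyldimethyl{[(3R)-3-methylpent-4-en-1-yl]oxy}silane | C=C[C@H](C)CCO[Si](C)(C)C(C)(C)C | intermediate
6 | 2-methylpent-1-en-3-one | C=C(C)C(=O)CC | starting material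
7 | 3-[(tert-butyldimethylsilyl)oxy]propanal | O=CCCO[Si](C)(C)C(C)(C)C | starting material
8 | (Z)-2-methylpenta-1,3-dien-3-yl diisopinocampheylborinate (Ipc groups from (−)-α-pinene) | C/C=C(\OB([C@H]1C[C@H]2C[C@@H]([C@@H]1C)C2(C)C)[C@H]1C[C@H]2C[C@@H]([C@@H]1C)C2(C)C)C(C)=C | intermediate (not isolated)
9 | (4R,5S)-7-[(tert-butyldimethylsilyl)oxy]-5-hydroxy-2,4-dimethylhept-1-en-3-one | C=C(C)C(=O)[C@H](C)[C@@H](O)CCO[Si](C)(C)C(C)(C)C | intermediate
10 | (4R,5S)-5,7-bis[(tert-butyldimethylsilyl)oxy]-2,4-dimethylhept-1-en-3-one | C=C(C)C(=O)[C@H](C)[C@@H](O[Si](C)(C)C(C)(C)C)CCO[Si](C)(C)C(C)(C)C | intermediate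
11 | (4R,5S)-5-[(tert-butyldimethylsilyl)oxy]-7-hydroxy-2,4-dimethylhept-1-en-3-one | C=C(C)C(=O)[C@H](C)[C@@H](O[Si](C)(C)C(C)(C)C)CCO | intermediate
12 | 3-(triphenyl-λ5-phosphanylidene)butan-2-one | CC(=O)C(C)=P(c1ccccc1)(c1ccccc1)c1ccccc1 | starting material
13 | (3S,4R)-3-[(tert-butyldimethylsilyl)oxy]-4,6-dimethyl-5-oxohept-6-enal | C=C(C)C(=O)[C@H](C)[C@@H](O[Si](C)(C)C(C)(C)C)CC=O | intermediate (not isolated)
14 | (3E,6S,7R)-6-[(tert-butyldimethylsilyl)oxy]-3,7,9-trimethyldeca-3,9-diene-2,8-dione | C=C(C)C(=O)[C@H](C)[C@@H](O[Si](C)(C)C(C)(C)C)C/C=C(\C)C(C)=O | intermediate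
15 | (4R,5S,7E)-5-[(tert-butyldimethylsilyl)oxy]-2,4,8-trimethyl-9-[(triethylsilyl)oxy]deca-1,7,9-trien-3-one | C=C(C)C(=O)[C@H](C)[C@@H](O[Si](C)(C)C(C)(C)C)C/C=C(\C)C(=C)O[Si](CC)(CC)CC | intermediate (not isolated)
16 | (2R,3S,4aS,8aS)-3-[(tert-butyldimethylsilyl)oxy]-2,5,8a-trimethyl-6-[(triethylsilyl)oxy]-3,4,4a,7,8,8a-hexahydronaphthalen-1(2H)-one (5α-H, 10β-methyl, 7β-OTBS, 8α-methyl) | CC[Si](CC)(CC)OC=1CC[C@]2(C)C(=O)[C@H](C)[C@@H](O[Si](C)(C)C(C)(C)C)C[C@H]2C=1C | intermediate
17 | potassium enolate of 16 (C8=C9 enolate) | CC[Si](CC)(CC)OC=1CC[C@]2(C)C(O[K])=C(C)[C@@H](O[Si](C)(C)C(C)(C)C)C[C@H]2C=1C | intermediate (not isolated)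
18 | (3S,4aS,8aS)-3-[(tert-butyldimethylsilyl)oxy]-2,5,8a-trimethyl-6-[(triethylsilyl)oxy]-3,4,4a,7,8,8a-hexahydronaphthalen-1-yl trifluoromethanesulfonate | CC[Si](CC)(CC)OC=1CC[C@]2(C)C(OS(=O)(=O)C(F)(F)F)=C(C)[C@@H](O[Si](C)(C)C(C)(C)C)C[C@H]2C=1C | intermediate
19 | 9-{(3S)-5-[(tert-butyldimethylsilyl)oxy]-3-methylpentyl}-9-borabicyclo[3.3.1]nonane | B1(CC[C@H](C)CCO[Si](C)(C)C(C)(C)C)C2CCCC1CCC2 | intermediate (not isolated)
20 | tert-butyl({(3S)-5-[(3S,4aR,8aS)-3-[(tert-butyldimethylsilyl)oxy]-2,5,8a-trimethyl-6-[(triethylsilyl)oxy]-3,4,4a,7,8,8a-hexahydronaphthalen-1-yl]-3-methylpentyl}oxy)dimethylsilane | CC[Si](CC)(CC)OC=1CC[C@]2(C)C(CC[C@H](C)CCO[Si](C)(C)C(C)(C)C)=C(C)[C@@H](O[Si](C)(C)C(C)(C)C)C[C@H]2C=1C | intermediate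
21 | lithium C3–C4 enolate formed from 20 | [Li]OC=1CC[C@]2(C)C(CC[C@H](C)CCO[Si](C)(C)C(C)(C)C)=C(C)[C@@H](O[Si](C)(C)C(C)(C)C)C[C@H]2C=1C | intermediate (not isolated)
22 | (4aS,7S,8aR)-7-[(tert-butyldimethylsilyl)oxy]-5-{(3S)-5-[(tert-butyldimethylsilyl)oxy]-3-methylpentyl}-1,1,4a,6-tetramethyl-3,4,4a,7,8,8a-hexahydronaphthalen-2(1H)-one, (13S)-7β,15-bis(TBS-oxy)labd-8-en-3-one | O=C1CC[C@]2(C)C(CC[C@H](C)CCO[Si](C)(C)C(C)(C)C)=C(C)[C@@H](O[Si](C)(C)C(C)(C)C)C[C@H]2C1(C)C | intermediate
23 | (2S,4aS,7S,8aR)-7-[(tert-butyldimethylsilyl)oxy]-5-{(3S)-5-[(tert-butyldimethylsilyl)oxy]-3-methylpentyl}-1,1,4a,6-tetramethyl-1,2,3,4,4a,7,8,8a-octahydronaphthalen-2-ol, the 3β-alcohol | O[C@H]1CC[C@]2(C)C(CC[C@H](C)CCO[Si](C)(C)C(C)(C)C)=C(C)[C@@H](O[Si](C)(C)C(C)(C)C)C[C@H]2C1(C)C | intermediate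
24 | (13S)-3β-methoxy-7β,15-bis[(tert-butyldimethylsilyl)oxy]labd-8-ene (5α-H, 10β-methyl) | CO[C@H]1CC[C@]2(C)C(CC[C@H](C)CCO[Si](C)(C)C(C)(C)C)=C(C)[C@@H](O[Si](C)(C)C(C)(C)C)C[C@H]2C1(C)C | intermediate
25 | (13S)-3β-methoxylabd-8-ene-7β,15-diol | CO[C@H]1CC[C@]2(C)C(CC[C@H](C)CCO)=C(C)[C@@H](O)C[C@H]2C1(C)C | intermediate (not isolated)
26 | (3S)-5-[(3S,4aR,6S,8aS)-3-acetoxy-6-methoxy-2,5,5,8a-tetramethyl-3,4,4a,5,6,7,8,8a-octahydronaphthalen-1-yl]-3-methylpentyl acetate, (13S)-3β-methoxylabd-8-ene-7β,15-diyl diacetate | CO[C@H]1CC[C@]2(C)C(CC[C@H](C)CCOC(C)=O)=C(C)[C@@H](OC(C)=O)C[C@H]2C1(C)C | target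

Total step count: 14. Longest linear sequence: 11 steps (steps 4 to 14, from 6 and 7 to 26); the side-chain branch (steps 1 to 3) joins at step 10.

Steps most likely to fail

Step 8. The cycloaddition may lose trans selectivity at the ring fusion, giving the C5 epimer through the transition state with the carbonyl endo. The fallback assumes C10 is still set correctly relative to C7. Whatever C5 mixture forms is carried through steps 9 and 10 unchanged, and the fallback sets out from 20. Saegusa–Ito oxidation (Pd(OAc)2, MeCN, 23 °C) erases C5 and should give the conjugated enone (4aR,7S)-7-[(tert-butyldimethylsilyl)oxy]-5-{(3S)-5-[(tert-butyldimethylsilyl)oxy]-3-methylpentyl}-1,4a,6-trimethyl-4,4a,7,8-tetrahydronaphthalen-2(3H)-one F1. Stork reductive methylation (Li, NH3–THF, −78 °C; then MeI) protonates C5 trans to the angular methyl, passes through lithium enolate 21 and methylates C4. The fallback comes back to the route at ketone 22.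

Step 10. Transmetalation and reductive elimination at the tetrasubstituted C9, flanked by quaternary C10 and the C8 methyl, may be too slow, so that β-hydride loss from the alkylpalladium or hydrolysis of the triflate takes over. The fallback uses a sterically undemanding sp partner and sets out from alkene 5. Bromination (Br2, CH2Cl2, −78 °C) should give tert-butyl{[(3R)-4,5-dibromo-3-methylpentyl]oxy}dimethylsilane F2. Double dehydrobromination (NaNH2, NH3–THF) should give tert-butyldimethyl{[(3R)-3-methylpent-4-yn-1-yl]oxy}silane F3. Sonogashira coupling of F3 with triflate 18 (Pd(PPh3)4, CuI, i-Pr2NH, DMF, 50 °C) should give the enyne tert-butyl({(3R)-5-[(3S,4aR,8aS)-3-[(tert-butyldimethylsilyl)oxy]-2,5,8a-trimethyl-6-[(triethylsilyl)oxy]-3,4,4a,7,8,8a-hexahydronaphthalen-1-yl]-3-methylpent-4-yn-1-yl}oxy)dimethylsilane F4. Diimide (2-nitrobenzenesulfonylhydrazide, Et3N, CH2Cl2) saturates only the triple bond and leaves the two tetrasubstituted alkenes. The fallback comes back to the route at 20.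

Step 4. The reagent-controlled aldol may give insufficient, or reversed, enantioface selectivity with an unhindered aliphatic aldehyde. The fallback switches to auxiliary control and sets out from aldehyde 7. Evans syn-aldol with commercial (R)-4-benzyl-3-propionyloxazolidin-2-one (Bu2BOTf, Et3N, CH2Cl2, −78 → 0 °C) should give (4R)-4-benzyl-3-{(2R,3S)-5-[(tert-butyldimethylsilyl)oxy]-3-hydroxy-2-methylpentanoyl}oxazolidin-2-one F5. Transamidation (MeNHOMe·HCl, AlMe3, THF) should give the Weinreb amide (2R,3S)-5-[(tert-butyldimethylsilyl)oxy]-3-hydroxy-N-methoxy-N,2-dimethylpentanamide F6. Silylation (TBSOTf, 2,6-lutidine) should give (2R,3S)-3,5-bis[(tert-butyldimethylsilyl)oxy]-N-methoxy-N,2-dimethylpentanamide F7. Addition of CH2=C(Me)MgBr (THF, 0 °C) brings the fallback back to the route at ketone 10.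

Further compounds
F1 | step 8 | (4aR,7S)-7-[(tert-butyldimethylsilyl)oxy]-5-{(3S)-5-[(tert-butyldimethylsilyl)oxy]-3-methylpentyl}-1,4a,6-trimethyl-4,4a,7,8-tetrahydronaphthalen-2(3H)-one | O=C1CC[C@]2(C)C(CC[C@H](C)CCO[Si](C)(C)C(C)(C)C)=C(C)[C@@H](O[Si](C)(C)C(C)(C)C)CC2=C1C
F2 | step 10 | tert-butyl{[(3R)-4,5-dibromo-3-methylpentyl]oxy}dimethylsilane (both C4 epimers) | BrCC(Br)[C@H](C)CCO[Si](C)(C)C(C)(C)C
F3 | step 10 | tert-butyldimethyl{[(3R)-3-methylpent-4-yn-1-yl]oxy}silane | C#C[C@H](C)CCO[Si](C)(C)C(C)(C)C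
F4 | step 10 | tert-butyl({(3R)-5-[(3S,4aR,8aS)-3-[(tert-butyldimethylsilyl)oxy]-2,5,8a-trimethyl-6-[(triethylsilyl)oxy]-3,4,4a,7,8,8a-hexahydronaphthalen-1-yl]-3-methylpent-4-yn-1-yl}oxy)dimethylsilane | CC[Si](CC)(CC)OC=1CC[C@]2(C)C(C#C[C@H](C)CCO[Si](C)(C)C(C)(C)C)=C(C)[C@@H](O[Si](C)(C)C(C)(C)C)C[C@H]2C=1C
F5 | step 4 | (4R)-4-benzyl-3-{(2R,3S)-5-[(tert-butyldimethylsilyl)oxy]-3-hydroxy-2-methylpentanoyl}oxazolidin-2-one | O=C1OC[C@@H](Cc2ccccc2)N1C(=O)[C@H](C)[C@@H](O)CCO[Si](C)(C)C(C)(C)C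
F6 | step 4 | (2R,3S)-5-[(tert-butyldimethylsilyl)oxy]-3-hydroxy-N-methoxy-N,2-dimethylpentanamide | CON(C)C(=O)[C@H](C)[C@@H](O)CCO[Si](C)(C)C(C)(C)C
F7 | step 4 | (2R,3S)-3,5-bis[(tert-butyldimethylsilyl)oxy]-N-methoxy-N,2-dimethylpentanamide | CON(C)C(=O)[C@H](C)[C@@H](O[Si](C)(C)C(C)(C)C)CCO[Si](C)(C)C(C)(C)C
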